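**Retrosynthetic overview**
- Tangeretin is taken back to nevadensin (methylation of the 5- and 7-hydroxyls), then to 6,8-dibromoacacetin (copper-catalysed C–OMe formation at C6 and C8), then to acacetin (bromination).
- Acacetin comes from a 2',4',6'-trihydroxychalcone by closing ring C (O1–C2 bond) and dehydrogenating C2–C3.
- The strategy rests on ring A: its C5, C7 and C8a oxygens alternate in the acetate pattern and C4a carries the C4(=O)–C3=C2–ring B cinnamoyl chain, so ring A plus that chain is a folded tetraketide. The C4a–C8a bond is therefore cut (Claisen closure of a 3,5,7-triketo ester masked as a 2-pyranone).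
- The pyranone comes from triacetic acid lactone (dianion, bond C4–C4a) and the Weinreb amide of 4-methoxycinnamic acid.
- Ring order: ring B is bought, ring A is closed in step 3, ring C in step 4; the C6 and C8 oxygens are added last.

Key step: step 3

Assumption: the 2',6'-dihydroxychalcone may close partly to its flavanone during acidic work-up of the key step; this is harmless, because the flavanone is the intermediate of the next step.

**Step 1**
Reactants: 1 (E)-4-methoxycinnamoyl chloride
Product: 2 (E)-N-methoxy-3-(4-methoxyphenyl)-N-methylprop-2-enamide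
Conditions: MeNHOMe·HCl (1.1 equiv), Et3N (2.3 equiv), CH2Cl2, 0 °C to rt
Reagents that add atoms: N,O-dimethylhydroxylamine hydrochloride, CNOC.Cl
Why: Nucleophilic acyl substitution of the acid chloride by the free hydroxylamine (Schotten–Baumann-type amidation, Et3N taking up both equivalents of HCl) should give the Weinreb amide without touching the E alkene.

**Step 2**
Reactants: 3 4-hydroxy-6-methyl-2H-pyran-2-one; 2 (E)-N-methoxy-3-(4-methoxyphenyl)-N-methylprop-2-enamide
Product: 5 4-hydroxy-6-[(3E)-4-(4-methoxyphenyl)-2-oxobut-3-en-1-yl]-2H-pyran-2-one (cinnamoylmethyl pyranone), via dilithiated pyranone 4 (not isolated)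
Conditions: LiN(iPr)2 (LDA, commercial solution, 2.3 equiv), THF, −78 °C, 1 h; then 2 (0.9 equiv), −78 to 0 °C; cold 1 M HCl
Reagents that add atoms: none
Why: LiN(iPr)2 removes the O–H and then a C6-methyl proton of 3, and the vinylogous dianion 4 should attack the amide carbonyl through its terminal carbon (Weinreb ketone synthesis, γ-acylation of a 1,3-dicarbonyl dianion), the chelated tetrahedral lithium adduct surviving until the acid quench so that neither a second addition nor quenching of 4 by the more acidic product occurs, while the hard lithium carbanion at −78 °C and the donor-substituted β-carbon disfavour conjugate addition.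

**Step 3**
Reactants: 5 4-hydroxy-6-[(3E)-4-(4-methoxyphenyl)-2-oxobut-3-en-1-yl]-2H-pyran-2-one
Product: 7 (E)-2',4',6'-trihydroxy-4-methoxychalcone, via triketo ester 6 (not isolated)
Conditions: Mg(OMe)2 (commercial solution in MeOH, 3 equiv), dry MeOH, reflux, N2; cold 1 M HCl
Reagents that add atoms: none
Why: Methoxide adds to the lactone carbonyl of 5 and opens the ring to the methyl 3,5,7-trioxo ester 6, held as its magnesium polyenolate; the carbon between the C5 and C7 ketones of 6 (future C4a) then attacks the ester carbonyl (future C8a), methoxide leaves, and the cyclohexanetrione tautomerises to the aromatic triol. The closest known reaction type is the Mg(OMe)2-promoted Claisen (Dieckmann-type) cyclisation of 3,5,7-triketo esters and of 6-(2-oxoalkyl)-4-hydroxy-2-pyranones to acylphloroglucinols. Ring A closes in the 6-exo-trig mode, the ester C=O lying outside the new ring. No stereocenter is formed, and the E alkene, which cannot enolise, is carried through unchanged. The step needs Claisen closure in preference to the aldol closure (C2 methylene onto the C7 ketone) that would give a resorcylate; the ester oxidation level (no free carboxylate), the doubly activated C6 carbanion and magnesium chelation of the 1,3,5-tricarbonyl array in anhydrous methanol bias the chain toward attack on the ester. Reversible side reactions (methoxide or an enolate oxygen adding to the enone) should drain into the aromatic product, whose formation is irreversible.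

**Step 4**
Reactants: 7 (E)-2',4',6'-trihydroxy-4-methoxychalcone
Product: 9 acacetin (5,7-dihydroxy-4'-methoxyflavone), via isosakuranetin 8 (not isolated)
Conditions: I2 (10 mol%), DMSO, 120 °C; aq Na2S2O3
Reagents that add atoms: none
Why: One of the two equivalent ortho hydroxyls adds to the enone (6-endo-trig oxa-Michael) to give flavanone 8, which iodine converts by C3 iodination and loss of HI into the flavone while DMSO reoxidises HI to I2, the standard I2/DMSO oxidative cyclisation of 2'-hydroxychalcones.

**Step 5**
Reactants: 9 acacetin
Product: 10 6,8-dibromo-5,7-dihydroxy-4'-methoxyflavone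
Conditions: NBS (2.1 equiv), DMF, 0 °C to rt, dark
Reagents that add atoms: N-bromosuccinimide, O=C1CCC(=O)N1Br
Why: Electrophilic aromatic bromination should go at C6 and C8, the only free positions of ring A and each ortho or para to two free hydroxyls, far faster than at the ring B carbons or at C3, which are deactivated by conjugation with the pyranone.

**Step 6**
Reactants: 10 6,8-dibromo-5,7-dihydroxy-4'-methoxyflavone
Product: 11 nevadensin (5,7-dihydroxy-6,8,4'-trimethoxyflavone)
Conditions: NaOMe (5 M in MeOH, 12 equiv), CuBr (30 mol%), DMF, 115 °C, N2; dilute HCl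
Reagents that add atoms: sodium methoxide, [Na+].[O-]C
Why: Ullmann-type copper-catalysed methanolysis of aryl bromides, well known for ortho-bromophenols (the bromovanillin-to-syringaldehyde type), should replace both bromines; the substrate reacts as its bis-phenoxide, which shields C2 from methoxide, and because C6 and C8 end with the same group any opening and reclosure of ring C through the 5-oxygen (Wessely–Moser type) is degenerate.

**Step 7**
Reactants: 11 nevadensin
Product: 12 tangeretin (5,6,7,8,4'-pentamethoxyflavone)
Conditions: Me2SO4 (4 equiv), K2CO3 (6 equiv), acetone, reflux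
Reagents that add atoms: dimethyl sulfate, COS(=O)(=O)OC
Why: Williamson O-methylation of both phenols, in which the chelated and flanked 5-hydroxyl is the slow one and is driven by excess dimethyl sulfate at reflux, no other nucleophilic site remaining.

**Compound list**
1 | (E)-4-methoxycinnamoyl chloride, (2E)-3-(4-methoxyphenyl)prop-2-enoyl chloride | COc1ccc(/C=C/C(Cl)=O)cc1 | starting material
2 | (E)-N-methoxy-3-(4-methoxyphenyl)-N-methylprop-2-enamide | COc1ccc(/C=C/C(=O)N(C)OC)cc1 | intermediate
3 | 4-hydroxy-6-methyl-2H-pyran-2-one (triacetic acid lactone) | Cc1cc(O)cc(=O)o1 | starting material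
4 | dilithiated pyranone: dilithium salt of 3, deprotonated at the 4-OH and at the C6 methyl | [Li+].[Li+].[CH2-]c1cc([O-])cc(=O)o1 | intermediate
5 | 4-hydroxy-6-[(3E)-4-(4-methoxyphenyl)-2-oxobut-3-en-1-yl]-2H-pyran-2-one | COc1ccc(/C=C/C(=O)Cc2cc(O)cc(=O)o2)cc1 | intermediate
6 | methyl (8E)-9-(4-methoxyphenyl)-3,5,7-trioxonon-8-enoate (present as magnesium chelate) | COC(=O)CC(=O)CC(=O)CC(=O)/C=C/c1ccc(OC)cc1 | intermediate
7 | (E)-2',4',6'-trihydroxy-4-methoxychalcone, (2E)-3-(4-methoxyphenyl)-1-(2,4,6-trihydroxyphenyl)prop-2-en-1-one | COc1ccc(/C=C/C(=O)c2c(O)cc(O)cc2O)cc1 | intermediate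
8 | isosakuranetin, racemic 5,7-dihydroxy-2-(4-methoxyphenyl)chroman-4-one | COc1ccc(C2CC(=O)c3c(O)cc(O)cc3O2)cc1 | intermediate
9 | acacetin, 5,7-dihydroxy-2-(4-methoxyphenyl)-4H-chromen-4-one | COc1ccc(-c2cc(=O)c3c(O)cc(O)cc3o2)cc1 | intermediate
10 | 6,8-dibromo-5,7-dihydroxy-2-(4-methoxyphenyl)-4H-chromen-4-one | COc1ccc(-c2cc(=O)c3c(O)c(Br)c(O)c(Br)c3o2)cc1 | intermediate
11 | nevadensin, 5,7-dihydroxy-6,8-dimethoxy-2-(4-methoxyphenyl)-4H-chromen-4-one | COc1ccc(-c2cc(=O)c3c(O)c(OC)c(O)c(OC)c3o2)cc1 | intermediate
12 | tangeretin, 5,6,7,8-tetramethoxy-2-(4-methoxyphenyl)-4H-chromen-4-one | COc1ccc(-c2cc(=O)c3c(OC)c(OC)c(OC)c(OC)c3o2)cc1 | target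

**Total step count:** 7
**Longest linear sequence:** 7 steps (1 to 12; pyranone 3 enters as a purchased partner in step 2)

**Steps most likely to fail**

1. Step 3 (key step). The chain may close through the wrong carbon (aldol condensation of the C2 methylene onto the C7 ketone, leading to a resorcylate), or methoxide may cleave the polyketo chain by retro-Claisen fragmentation. Fallback, setting out from Weinreb amide 2 and coming back at chalcone 7: ring A is taken from a preformed phloroglucinol. 1,3,5-Tris(methoxymethoxy)benzene F1 is lithiated between two of its ether groups with n-BuLi in THF at 0 °C to give 2,4,6-tris(methoxymethoxy)phenyllithium F2. This is added at −78 °C to amide 2 (Weinreb ketone synthesis) to give (E)-3-(4-methoxyphenyl)-1-[2,4,6-tris(methoxymethoxy)phenyl]prop-2-en-1-one F3. HCl in methanol then removes the three acetals and delivers chalcone 7 for step 4.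

2. Step 6. Reductive loss of bromine (hydrodebromination) may compete, and the second substitution may stall on the electron-rich bis-phenoxide. Fallback, setting out from dibromide 10 and coming back at tangeretin 12: the phenols are methylated first (Me2SO4, K2CO3, acetone, reflux) to give 6,8-dibromo-5,7-dimethoxy-2-(4-methoxyphenyl)-4H-chromen-4-one F4. Both bromines of this neutral ether are then exchanged by palladium-catalysed C–O coupling with methanol (Pd2(dba)3 as zerovalent palladium source, tBuBrettPhos, Cs2CO3, MeOH in toluene, 80 °C), which gives 12 directly.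

3. Step 2. The dianion may add to the β-carbon of the cinnamamide (conjugate addition) instead of the carbonyl, or it may form incompletely because of poor solubility. Fallback, setting out from pyranone 3 and coming back at pyranone 5: dianion 4 is added to the carbonyl of (E)-4-methoxycinnamaldehyde F5 (aldol addition, THF, −78 °C) to give racemic 4-hydroxy-6-[(3E)-2-hydroxy-4-(4-methoxyphenyl)but-3-en-1-yl]-2H-pyran-2-one F6. Its allylic alcohol is then oxidised with MnO2 in acetone at rt to ketone 5.

**Further compounds**
F1 | step 3 | 1,3,5-tris(methoxymethoxy)benzene | COCOc1cc(OCOC)cc(OCOC)c1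
F2 | step 3 | 2,4,6-tris(methoxymethoxy)phenyllithium | [Li]c1c(OCOC)cc(OCOC)cc1OCOC
F3 | step 3 | (E)-3-(4-methoxyphenyl)-1-[2,4,6-tris(methoxymethoxy)phenyl]prop-2-en-1-one | COCOc1cc(OCOC)c(C(=O)/C=C/c2ccc(OC)cc2)c(OCOC)c1
F4 | step 6 | 6,8-dibromo-5,7-dimethoxy-2-(4-methoxyphenyl)-4H-chromen-4-one | COc1ccc(-c2cc(=O)c3c(OC)c(Br)c(OC)c(Br)c3o2)cc1
F5 | step 2 | (E)-4-methoxycinnamaldehyde | COc1ccc(/C=C/C=O)cc1
F6 | step 2 | racemic 4-hydroxy-6-[(3E)-2-hydroxy-4-(4-methoxyphenyl)but-3-en-1-yl]-2H-pyran-2-one | COc1ccc(/C=C/C(O)Cc2cc(O)cc(=O)o2)cc1
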